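**Plan**

1. Retrosynthesis: the oxirane oxygen on C5–C6 is removed first (hydroxyl-directed epoxidation), then the C4–H bond (enantioselective ketone reduction); the carbocycle is then traced back through a quinone monoketal and bisketal to a 2,5-dimethoxyarene.
2. The feature that allows the chain to be joined: on the ring C1–C6, C1' and the acetoxymethyl carbon are para benzylic carbons of that arene, and C3' carries a methyl on an E-alkene. C1'–C2' and C3'–CH3 are therefore cut together (alkyne methylalumination, then benzylic coupling with a symmetrical bis(chloromethyl)arene).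
3. The chain is cut further at C4'–C5' (propargylation of a geranyl bromide) and at C12'–O (allylic oxidation of geranyl acetate).
4. Forward: geranyl acetate to the C11 dienyne (steps 1–6); three-component union with AlMe3 and the dichloride (step 7); acetate for chloride, anodic dearomatisation, monohydrolysis (steps 8–11); reduction, epoxidation, deprotection (steps 12–14). The six-membered ring is the commercial arene and is never closed; the oxirane is the only ring formed (step 13).
5. Stereochemistry: 6'E and 10'E come from geranyl acetate and the E-selective allylic oxidation, 2'E from syn-carboalumination, C4 from an (R)-CBS reduction, and C5/C6 from oxygen delivery cis to the C4 hydroxyl.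

Key step: step 7

Remark: ring atoms are numbered C1 (C=O), C2 (=CH), C3 (C–CH2OAc), C4 (CHOH), C5 (oxirane CH), C6 (oxirane C carrying the chain C1'–C12'). The given SMILES corresponds to (4R,5R,6R), with the oxirane cis to the C4 hydroxyl. TBS = tert-butyldimethylsilyl; "chain" = (2E,6E,10E)-12-(TBS-oxy)-3,7,11-trimethyldodeca-2,6,10-trien-1-yl.

**Route**

Step 1
Reactants: 1 geranyl acetate
Product: 2 (2E,6E)-8-hydroxy-3,7-dimethylocta-2,6-dien-1-yl acetate
Conditions: SeO2 (cat.), salicylic acid (cat.), t-BuOOH, CH2Cl2, rt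
Reagents that add atoms: tert-butyl hydroperoxide, CC(C)(C)OO
Why: Riley allylic oxidation in its catalytic form (ene reaction, then [2,3]-sigmatropic shift) should hydroxylate the (E)-methyl of the terminal trisubstituted alkene, the alkene next to the acetate being inductively deactivated, and the sigmatropic transition state keeps the new allylic alcohol E.

Step 2
Reactants: 2 (2E,6E)-8-hydroxy-3,7-dimethylocta-2,6-dien-1-yl acetate
Product: 3 (2E,6E)-8-(TBS-oxy)-3,7-dimethylocta-2,6-dien-1-yl acetate
Conditions: TBSCl, imidazole, DMF, rt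
Reagents that add atoms: tert-butyldimethylsilyl chloride, CC(C)(C)[Si](C)(C)Cl
Why: Imidazole-promoted silylation of a primary alcohol gives an ether expected to survive organolithium, AlMe3, methanolic base and dilute acetic acid in the later steps.

Step 3
Reactants: 3 (2E,6E)-8-(TBS-oxy)-3,7-dimethylocta-2,6-dien-1-yl acetate
Product: 4 (2E,6E)-8-(TBS-oxy)-3,7-dimethylocta-2,6-dien-1-ol
Conditions: K2CO3 (cat.), MeOH, rt
Reagents that add atoms: none
Why: Base-catalysed transesterification with methanol frees the primary allylic alcohol, while the hindered silyl ether is inert to methoxide at this temperature.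

Step 4
Reactants: 4 (2E,6E)-8-(TBS-oxy)-3,7-dimethylocta-2,6-dien-1-ol
Product: 5 tert-butyl{[(2E,6E)-8-bromo-2,6-dimethylocta-2,6-dien-1-yl]oxy}dimethylsilane
Conditions: CBr4, PPh3, CH2Cl2, 0 °C
Reagents that add atoms: carbon tetrabromide, BrC(Br)(Br)Br
Why: Appel reaction, in which bromide displaces the alkoxyphosphonium ion in SN2 fashion under neutral conditions, so the silyl ether and both alkene geometries are untouched.

Step 5
Reactants: 5 tert-butyl{[(2E,6E)-8-bromo-2,6-dimethylocta-2,6-dien-1-yl]oxy}dimethylsilane; 6 1-(trimethylsilyl)propyne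
Product: 8 (5E,9E)-11-(TBS-oxy)-6,10-dimethyl-1-(trimethylsilyl)undeca-5,9-dien-1-yne, via 3-lithio-1-(trimethylsilyl)propyne 7 (not isolated)
Conditions: 6, n-BuLi, THF, −78 °C; then 5, −78 °C → 0 °C
Reagents that add atoms: none
Why: Propargylic lithiation followed by SN2 alkylation of the primary allylic bromide forms C4'–C5', the silyl group steering the ambident anion to react at its propargylic rather than its allenic terminus.

Step 6
Reactants: 8 (5E,9E)-11-(TBS-oxy)-6,10-dimethyl-1-(trimethylsilyl)undeca-5,9-dien-1-yne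
Product: 9 (5E,9E)-11-(TBS-oxy)-6,10-dimethylundeca-5,9-dien-1-yne
Conditions: K2CO3, MeOH, rt
Reagents that add atoms: none
Why: Methoxide-induced protodesilylation cleaves the alkynyl–silicon bond (acetylide leaving group, unhindered silicon), while the tert-butyldimethylsilyl ether has no comparable leaving group and stays.

Step 7
Reactants: 9 (5E,9E)-11-(TBS-oxy)-6,10-dimethylundeca-5,9-dien-1-yne; 10 trimethylaluminium; 11 1,4-bis(chloromethyl)-2,5-dimethoxybenzene
Product: 13 1-(chloromethyl)-2,5-dimethoxy-4-(chain)benzene, via (E)-alkenyldimethylalane 12 (not isolated)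
Conditions: AlMe3 (2 equiv), Cp2ZrCl2 (0.25 equiv), ClCH2CH2Cl, 0 °C → rt; volatiles removed; then 11 (3 equiv), NiCl2(PPh3)2 (5 mol%) reduced with n-BuLi (10 mol%) to zerovalent nickel, THF, rt
Reagents that add atoms: none
Why: The methylzirconocene species formed from Cp2ZrCl2 and AlMe3 adds methyl and metal syn across the terminal alkyne of 9 with methyl on the internal carbon, and exchange to aluminium gives the (E)-alkenylalane 12, which fixes C3'–CH3 and the 2'E geometry. Zerovalent nickel then inserts into one benzylic C–Cl bond of 11, the alkenyl group passes from aluminium to nickel in preference to methyl, and reductive elimination forms C1'–C2' with retention of alkene geometry. The closest known reaction type is the Negishi carboalumination of terminal alkynes followed by nickel- or palladium-catalysed coupling of the alkenylalane with benzylic chlorides, a sequence established for polyprenyl chains. No ring is closed and no stereocentre is created; the only stereochemical element is the trisubstituted alkene, controlled by the syn mode of carbometalation. The step needs mono-coupling of a dichloride with two equivalent ends, which is secured only statistically by a threefold excess of 11 (recovered); excess AlMe3 is removed beforehand to avoid methyl transfer, THF tempers the Lewis acidity of the aluminium species so that the electron-rich benzylic chlorides are not ionised, and the silyl ether and trisubstituted alkenes are inert.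

Step 8
Reactants: 13 1-(chloromethyl)-2,5-dimethoxy-4-(chain)benzene
Product: 14 2,5-dimethoxy-4-(chain)benzyl acetate
Conditions: KOAc, DMF, 50 °C
Reagents that add atoms: potassium acetate, CC(=O)[O-].[K+]
Why: SN2 displacement of the activated benzylic chloride by acetate in a dipolar aprotic solvent installs the oxygen of the future acetoxymethyl group and removes a halide that would be solvolysed to a methyl ether in step 9.

Step 9
Reactants: 14 2,5-dimethoxy-4-(chain)benzyl acetate
Product: 16 [3,3,6,6-tetramethoxy-4-(chain)cyclohexa-1,4-dien-1-yl]methanol, via 2,5-dimethoxy-4-(chain)benzyl alcohol 15 (not isolated)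
Conditions: 1% KOH/MeOH, 0 °C; then constant-current electrolysis, Pt anode, undivided cell, 0 °C
Reagents that add atoms: methanol, CO
Why: The methanolic hydroxide first removes the acetate by transesterification, and anodic bis-ketalisation (two-electron oxidation of a hydroquinone dimethyl ether in basic methanol) then adds methoxide at C1 and C4, the arene being oxidised at a potential well below that of the isolated trisubstituted alkenes.

Step 10
Reactants: 16 [3,3,6,6-tetramethoxy-4-(chain)cyclohexa-1,4-dien-1-yl]methanol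
Product: 17 [3,3,6,6-tetramethoxy-4-(chain)cyclohexa-1,4-dien-1-yl]methyl acetate
Conditions: Ac2O, Et3N, DMAP (cat.), CH2Cl2, 0 °C
Reagents that add atoms: acetic anhydride, CC(=O)OC(C)=O
Why: DMAP-catalysed acylation of the primary allylic alcohol under basic conditions leaves the acid-labile ketals untouched and puts in place the acetate that lowers the electron density of C2=C3 for steps 11 and 13.

Step 11
Reactants: 17 [3,3,6,6-tetramethoxy-4-(chain)cyclohexa-1,4-dien-1-yl]methyl acetate
Product: 18 [3,3-dimethoxy-6-oxo-4-(chain)cyclohexa-1,4-dien-1-yl]methyl acetate (C4 ketone, C1 dimethyl ketal)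
Conditions: dilute aq. AcOH, acetone, 0 °C, stopped at the monoketal
Reagents that add atoms: water, O
Why: Acid-catalysed monohydrolysis of a quinone bisketal: loss of methanol from C4 gives an oxocarbenium ion whose charge is shared by C2 and C6, where the alkyl chain stabilises it, whereas ionisation at C1 would place charge on C3 next to the inductively withdrawing acetoxymethyl group, so water should enter at C4, and the dienone formed is far less basic than the bisketal and resists a second hydrolysis.

Step 12
Reactants: 18 [3,3-dimethoxy-6-oxo-4-(chain)cyclohexa-1,4-dien-1-yl]methyl acetate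
Product: 19 [(6S)-6-hydroxy-3,3-dimethoxy-4-(chain)cyclohexa-1,4-dien-1-yl]methyl acetate (4S in ring numbering)
Conditions: (R)-Me-CBS oxazaborolidine (20 mol%), catecholborane, toluene, −78 °C; MeOH, then pH 8 buffer
Reagents that add atoms: none
Why: Corey–Bakshi–Shibata reduction of an α-substituted cross-conjugated enone: the ketone should bind the catalyst boron through the oxygen lone pair on the side of the unsubstituted C5–H, the C3 arm with its acetoxymethyl group acting as the large substituent, so that the (R)-catalyst delivers hydride to the face that makes C4 (S) in 19 (the same spatial arrangement as 4R in 20 and 21, where only substituent priorities change), while catecholborane at −78 °C spares acetate, ketal and silyl ether and the buffered work-up avoids acid-induced aromatisation.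

Step 13
Reactants: 19 [(6S)-6-hydroxy-3,3-dimethoxy-4-(chain)cyclohexa-1,4-dien-1-yl]methyl acetate
Product: 20 [(1R,5R,6R)-5-hydroxy-2,2-dimethoxy-1-(chain)-7-oxabicyclo[4.1.0]hept-3-en-4-yl]methyl acetate (4R,5R,6R in ring numbering)
Conditions: VO(acac)2 (5 mol%), t-BuOOH (decane solution), toluene, 0 °C
Reagents that add atoms: tert-butyl hydroperoxide, CC(C)(C)OO
Why: Hydroxyl-directed epoxidation through an oxovanadium tert-butylperoxide complex: the C4 alkoxide binds vanadium and oxygen is delivered to the alkene face cis to it, which sets C5 and C6 as 5R,6R; of the two ring alkenes allylic to C4 the alkyl-substituted C5=C6 is the more nucleophilic, C2=C3 being deactivated by the acetoxymethyl group, and the chain alkenes have no hydroxyl within reach.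

Step 14
Reactants: 20 [(1R,5R,6R)-5-hydroxy-2,2-dimethoxy-1-(chain)-7-oxabicyclo[4.1.0]hept-3-en-4-yl]methyl acetate
Product: 21 (4R,5R,6R)-3-(acetoxymethyl)-5,6-epoxy-4-hydroxy-6-[(2E,6E,10E)-12-hydroxy-3,7,11-trimethyldodeca-2,6,10-trien-1-yl]cyclohex-2-en-1-one
Conditions: 48% aq. HF, MeCN, 0 °C
Reagents that add atoms: water, O
Why: Acid-mediated global deprotection: aqueous HF hydrolyses the allylic dimethyl ketal to the C1 enone and cleaves the primary silyl ether as the silyl fluoride, conditions under which the acetate, the oxirane (deactivated toward acid opening by the adjacent carbonyl carbon) and the chain alkenes should persist, and no stereocentre is touched.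

**Compound list**

1 | geranyl acetate | CC(C)=CCC/C(C)=C/COC(C)=O | starting material
2 | (2E,6E)-8-hydroxy-3,7-dimethylocta-2,6-dien-1-yl acetate | CC(=O)OC/C=C(\C)CC/C=C(\C)CO | intermediate
3 | (2E,6E)-8-(TBS-oxy)-3,7-dimethylocta-2,6-dien-1-yl acetate | CC(=O)OC/C=C(\C)CC/C=C(\C)CO[Si](C)(C)C(C)(C)C | intermediate
4 | (2E,6E)-8-(TBS-oxy)-3,7-dimethylocta-2,6-dien-1-ol | OC/C=C(\C)CC/C=C(\C)CO[Si](C)(C)C(C)(C)C | intermediate
5 | tert-butyl{[(2E,6E)-8-bromo-2,6-dimethylocta-2,6-dien-1-yl]oxy}dimethylsilane | BrC/C=C(\C)CC/C=C(\C)CO[Si](C)(C)C(C)(C)C | intermediate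
6 | 1-(trimethylsilyl)propyne | CC#C[Si](C)(C)C | starting material
7 | 3-lithio-1-(trimethylsilyl)propyne | [Li]CC#C[Si](C)(C)C | intermediate (not isolated)
8 | (5E,9E)-11-(TBS-oxy)-6,10-dimethyl-1-(trimethylsilyl)undeca-5,9-dien-1-yne | C[Si](C)(C)C#CCC/C=C(\C)CC/C=C(\C)CO[Si](C)(C)C(C)(C)C | intermediate
9 | (5E,9E)-11-(TBS-oxy)-6,10-dimethylundeca-5,9-dien-1-yne | C#CCC/C=C(\C)CC/C=C(\C)CO[Si](C)(C)C(C)(C)C | intermediate
10 | trimethylaluminium | C[Al](C)C | starting material
11 | 1,4-bis(chloromethyl)-2,5-dimethoxybenzene | ClCc1cc(OC)c(CCl)cc1OC | starting material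
12 | dimethyl[(1E,5E,9E)-11-(TBS-oxy)-2,6,10-trimethylundeca-1,5,9-trien-1-yl]alane | C[Al](C)/C=C(\C)CC/C=C(\C)CC/C=C(\C)CO[Si](C)(C)C(C)(C)C | intermediate (not isolated)
13 | 1-(chloromethyl)-2,5-dimethoxy-4-[(2E,6E,10E)-12-(TBS-oxy)-3,7,11-trimethyldodeca-2,6,10-trien-1-yl]benzene | ClCc1cc(OC)c(C/C=C(\C)CC/C=C(\C)CC/C=C(\C)CO[Si](C)(C)C(C)(C)C)cc1OC | intermediate
14 | 2,5-dimethoxy-4-(chain)benzyl acetate | CC(=O)OCc1cc(OC)c(C/C=C(\C)CC/C=C(\C)CC/C=C(\C)CO[Si](C)(C)C(C)(C)C)cc1OC | intermediate
15 | 2,5-dimethoxy-4-(chain)benzyl alcohol | OCc1cc(OC)c(C/C=C(\C)CC/C=C(\C)CC/C=C(\C)CO[Si](C)(C)C(C)(C)C)cc1OC | intermediate (not isolated)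
16 | [3,3,6,6-tetramethoxy-4-(chain)cyclohexa-1,4-dien-1-yl]methanol | OCC1=CC(OC)(OC)C(C/C=C(\C)CC/C=C(\C)CC/C=C(\C)CO[Si](C)(C)C(C)(C)C)=CC1(OC)OC | intermediate
17 | [3,3,6,6-tetramethoxy-4-(chain)cyclohexa-1,4-dien-1-yl]methyl acetate | CC(=O)OCC1=CC(OC)(OC)C(C/C=C(\C)CC/C=C(\C)CC/C=C(\C)CO[Si](C)(C)C(C)(C)C)=CC1(OC)OC | intermediate
18 | [3,3-dimethoxy-6-oxo-4-(chain)cyclohexa-1,4-dien-1-yl]methyl acetate | CC(=O)OCC1=CC(OC)(OC)C(C/C=C(\C)CC/C=C(\C)CC/C=C(\C)CO[Si](C)(C)C(C)(C)C)=CC1=O | intermediate
19 | [(6S)-6-hydroxy-3,3-dimethoxy-4-(chain)cyclohexa-1,4-dien-1-yl]methyl acetate | CC(=O)OCC1=CC(OC)(OC)C(C/C=C(\C)CC/C=C(\C)CC/C=C(\C)CO[Si](C)(C)C(C)(C)C)=C[C@@H]1O | intermediate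
20 | [(1R,5R,6R)-5-hydroxy-2,2-dimethoxy-1-(chain)-7-oxabicyclo[4.1.0]hept-3-en-4-yl]methyl acetate | CC(=O)OCC1=CC(OC)(OC)[C@]2(C/C=C(\C)CC/C=C(\C)CC/C=C(\C)CO[Si](C)(C)C(C)(C)C)O[C@@H]2[C@@H]1O | intermediate
21 | (4R,5R,6R)-3-(acetoxymethyl)-5,6-epoxy-4-hydroxy-6-[(2E,6E,10E)-12-hydroxy-3,7,11-trimethyldodeca-2,6,10-trien-1-yl]cyclohex-2-en-1-one | CC(=O)OCC1=CC(=O)[C@]2(C/C=C(\C)CC/C=C(\C)CC/C=C(\C)CO)O[C@@H]2[C@@H]1O | target

**Step count**

Total steps: 14. Longest linear sequence: 14 steps (from geranyl acetate 1; compounds 6, 10 and 11 are commercial).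

**Steps most likely to fail**

Step 11. Methanol may be lost from the C1 ketal as well as, or instead of, the C4 ketal, because the two substituents bias the ionisation only moderately, and hydrolysis may run on to the quinone. The fallback fixes the regiochemistry through a phenol and sets out from 13. N-Methylmorpholine N-oxide in MeCN would oxidise the benzylic chloride to 2,5-dimethoxy-4-(chain)benzaldehyde F1. MgI2 etherate would then cleave, under chelation control, only the methyl ether ortho to the formyl group to give 2-hydroxy-5-methoxy-4-(chain)benzaldehyde F2. NaBH4 in MeOH would reduce this to 2-(hydroxymethyl)-4-methoxy-5-(chain)phenol F3. Oxidative dearomatisation with PhI(OAc)2 in MeOH places the carbonyl at the former phenol carbon (C4) and the ketal at the methoxy-bearing carbon (C1), giving 2-(hydroxymethyl)-4,4-dimethoxy-5-(chain)cyclohexa-2,5-dien-1-one F4. Acetylation with Ac2O and pyridine returns to 18.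

Step 12. The catalyst may discriminate poorly between the two faces of a carbonyl flanked by two sp2 carbons, and the bis-allylic alcohol may lose methanol and aromatise on contact with acid. The fallback separates reduction from enantiocontrol and sets out from 18. Luche reduction (NaBH4, CeCl3·7H2O, MeOH, −78 °C) would give racemic [6-hydroxy-3,3-dimethoxy-4-(chain)cyclohexa-1,4-dien-1-yl]methyl acetate F5. Kinetic resolution with Burkholderia cepacia lipase and vinyl acetate in t-BuOMe should, by the usual empirical size rule for secondary alcohols, acylate the (R)-enantiomer to [(6R)-6-acetoxy-3,3-dimethoxy-4-(chain)cyclohexa-1,4-dien-1-yl]methyl acetate F6. The unreacted (S)-alcohol is 19, where the route is rejoined; the sense of the enzyme's preference would have to be confirmed.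

Step 13. Oxygen may be transferred to C2=C3, which is also allylic to the C4 hydroxyl, if the acetoxymethyl group does not deactivate it enough. The fallback takes that alkene out of electrophilic reach by conjugation and sets out from 19. K2CO3 in MeOH would remove the acetate to give (6S)-6-hydroxy-3,3-dimethoxy-4-(chain)cyclohexa-1,4-dien-1-yl]methanol F7. TEMPO (cat.) with PhI(OAc)2 in NaHCO3-buffered CH2Cl2 would oxidise only the primary allylic alcohol to (6S)-6-hydroxy-3,3-dimethoxy-4-(chain)cyclohexa-1,4-diene-1-carbaldehyde F8. VO(acac)2 and t-BuOOH can then epoxidise only C5=C6, cis to the hydroxyl, giving (1R,5R,6R)-5-hydroxy-2,2-dimethoxy-1-(chain)-7-oxabicyclo[4.1.0]hept-3-ene-4-carbaldehyde F9. NaBH4 with CeCl3·7H2O at −78 °C would reduce the aldehyde to [(1R,5R,6R)-5-hydroxy-2,2-dimethoxy-1-(chain)-7-oxabicyclo[4.1.0]hept-3-en-4-yl]methanol F10. Acetyl chloride and 2,4,6-collidine at −78 °C would acetylate the primary hydroxyl only and return to 20.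

**Further compounds**

F1 | step 11 | 2,5-dimethoxy-4-(chain)benzaldehyde | O=Cc1cc(OC)c(C/C=C(\C)CC/C=C(\C)CC/C=C(\C)CO[Si](C)(C)C(C)(C)C)cc1OC
F2 | step 11 | 2-hydroxy-5-methoxy-4-(chain)benzaldehyde | O=Cc1cc(OC)c(C/C=C(\C)CC/C=C(\C)CC/C=C(\C)CO[Si](C)(C)C(C)(C)C)cc1O
F3 | step 11 | 2-(hydroxymethyl)-4-methoxy-5-(chain)phenol | OCc1cc(OC)c(C/C=C(\C)CC/C=C(\C)CC/C=C(\C)CO[Si](C)(C)C(C)(C)C)cc1O
F4 | step 11 | 2-(hydroxymethyl)-4,4-dimethoxy-5-(chain)cyclohexa-2,5-dien-1-one | OCC1=CC(OC)(OC)C(C/C=C(\C)CC/C=C(\C)CC/C=C(\C)CO[Si](C)(C)C(C)(C)C)=CC1=O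
F5 | step 12 | racemic [6-hydroxy-3,3-dimethoxy-4-(chain)cyclohexa-1,4-dien-1-yl]methyl acetate | CC(=O)OCC1=CC(OC)(OC)C(C/C=C(\C)CC/C=C(\C)CC/C=C(\C)CO[Si](C)(C)C(C)(C)C)=CC1O
F6 | step 12 | [(6R)-6-acetoxy-3,3-dimethoxy-4-(chain)cyclohexa-1,4-dien-1-yl]methyl acetate | CC(=O)OCC1=CC(OC)(OC)C(C/C=C(\C)CC/C=C(\C)CC/C=C(\C)CO[Si](C)(C)C(C)(C)C)=C[C@H]1OC(C)=O
F7 | step 13 | [(6S)-6-hydroxy-3,3-dimethoxy-4-(chain)cyclohexa-1,4-dien-1-yl]methanol | OCC1=CC(OC)(OC)C(C/C=C(\C)CC/C=C(\C)CC/C=C(\C)CO[Si](C)(C)C(C)(C)C)=C[C@@H]1O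
F8 | step 13 | (6S)-6-hydroxy-3,3-dimethoxy-4-(chain)cyclohexa-1,4-diene-1-carbaldehyde | O=CC1=CC(OC)(OC)C(C/C=C(\C)CC/C=C(\C)CC/C=C(\C)CO[Si](C)(C)C(C)(C)C)=C[C@@H]1O
F9 | step 13 | (1R,5R,6R)-5-hydroxy-2,2-dimethoxy-1-(chain)-7-oxabicyclo[4.1.0]hept-3-ene-4-carbaldehyde | O=CC1=CC(OC)(OC)[C@]2(C/C=C(\C)CC/C=C(\C)CC/C=C(\C)CO[Si](C)(C)C(C)(C)C)O[C@@H]2[C@@H]1O
F10 | step 13 | [(1R,5R,6R)-5-hydroxy-2,2-dimethoxy-1-(chain)-7-oxabicyclo[4.1.0]hept-3-en-4-yl]methanol | OCC1=CC(OC)(OC)[C@]2(C/C=C(\C)CC/C=C(\C)CC/C=C(\C)CO[Si](C)(C)C(C)(C)C)O[C@@H]2[C@@H]1O
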